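**Retrosynthetic overview** (ring A = benzo ring of the chromone, ring C = pyranone ring, ring B = pendant benzene ring, ring D = dimethyl-dihydropyran ring fused to ring B)
- The target comes from its ring-B benzyl ether by hydrogenolysis.
- The strategy rests on ring A (C4a, C5, C6, C7, C8, C8a): it is fused to ring C at C4a–C8a and carries hydroxyls on C5 and C7, the 1,3-dioxygen pattern of an acetoacetate-derived 1,3-bis(silyloxy)diene. C4a–C8a is at the same time the second enone double bond of a 4-pyranone that already holds ring B on C3, so ring A is cut at C8–C8a and C4a–C5, and a bromine on the pyranone carbon that becomes C4a pays for the aromatisation.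
- The 3-aryl-5-bromo-4-pyranone comes from one Suzuki coupling of symmetrical 3,5-dibromo-4H-pyran-4-one with a chroman-6-yl boronate.
- The boronate comes from 8-benzyloxy-6-bromo-2,2-dimethylchroman, whose ring D is made by an o-quinone methide/isobutene cycloaddition on reduced 5-bromo-o-vanillin.
- Order of ring formation: ring D first (ring B is bought as the arene), ring C is bought as 4H-pyran-4-one, ring A last.

Key step: step 10

Remark on the chemistry: the double-bond geometry of the silyl enol ether of methyl acetoacetate (an E/Z mixture) and of the ketene acetal bond of the diene made from it (drawn 1Z) is taken to be of no consequence, because both carbons end as sp2 carbons of ring A.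

**Step 1**
Reactants: 1 5-bromo-2-hydroxy-3-methoxybenzaldehyde
Product: 2 4-bromo-2-(hydroxymethyl)-6-methoxyphenol
Conditions: NaBH4, MeOH/THF, 0 °C
Reagents that add atoms: none
Why: Borohydride reduction of an aryl aldehyde is fast at 0 °C and should leave the aryl bromide, the phenol and the methyl ether untouched (carbonyl reduction).

**Step 2**
Reactants: 2 4-bromo-2-(hydroxymethyl)-6-methoxyphenol; 3 isobutene
Product: 5 6-bromo-8-methoxy-2,2-dimethylchroman, via o-quinone methide 4 (not isolated)
Conditions: isobutene (excess, condensed), toluene, sealed steel autoclave, 170 °C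
Reagents that add atoms: none
Why: Thermal loss of water from the salicyl alcohol should give o-quinone methide 4, which undergoes an inverse-electron-demand hetero-Diels–Alder reaction with isobutene in which the electrophilic exocyclic methylene bonds to the CH2 terminus of the alkene and the oxygen to the tertiary carbon, so only the 2,2-dimethylchroman regioisomer is expected.

**Step 3**
Reactants: 5 6-bromo-8-methoxy-2,2-dimethylchroman
Product: 6 6-bromo-2,2-dimethylchroman-8-ol
Conditions: BBr3 (1.2 equiv), CH2Cl2, −78 → 0 °C; H2O
Reagents that add atoms: none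
Why: BBr3 binds the methoxy oxygen and bromide attacks the methyl group (Lewis acid-mediated demethylation); with about one equivalent at low temperature the methyl ether should be cleaved faster than the tertiary alkyl aryl ether of ring D, as in demethylations of other 2,2-dimethylchroman ethers.

**Step 4**
Reactants: 6 6-bromo-2,2-dimethylchroman-8-ol
Product: 7 8-(benzyloxy)-6-bromo-2,2-dimethylchroman
Conditions: BnBr, K2CO3, DMF, 60 °C
Reagents that add atoms: benzyl bromide, BrCc1ccccc1
Why: Williamson ether synthesis on the only free phenol; the benzyl ether should withstand the borylation, the coupling and the silyl triflate of the later steps.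

**Step 5**
Reactants: 7 8-(benzyloxy)-6-bromo-2,2-dimethylchroman
Product: 8 2-[8-(benzyloxy)-2,2-dimethylchroman-6-yl]-4,4,5,5-tetramethyl-1,3,2-dioxaborolane
Conditions: B2pin2, PdCl2(dppf) (cat.), KOAc, 1,4-dioxane, 90 °C
Reagents that add atoms: bis(pinacolato)diboron, CC1(C)OB(OC1(C)C)B1OC(C)(C)C(C)(C)O1
Why: Miyaura borylation of an unhindered aryl bromide; KOAc is too weak a base to let the boronate couple with unreacted bromide.

**Step 6**
Reactants: 9 4H-pyran-4-one
Product: 11 3,5-dibromo-4H-pyran-4-one, via 3-bromo-4H-pyran-4-one 10 (not isolated)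
Conditions: Br2 (2.2 equiv), CH2Cl2, 0 → 20 °C; pyridine, 20 °C
Reagents that add atoms: bromine, BrBr
Why: Bromine adds to the enol ether double bond and pyridine removes the acidic α-hydrogen with loss of bromide (α-bromination of a vinylogous ester by addition–elimination, as for chromone to 3-bromochromone); a second cycle on the other enone should give the symmetrical dibromide.

**Step 7**
Reactants: 8 2-[8-(benzyloxy)-2,2-dimethylchroman-6-yl]-4,4,5,5-tetramethyl-1,3,2-dioxaborolane; 11 3,5-dibromo-4H-pyran-4-one
Product: 12 3-[8-(benzyloxy)-2,2-dimethylchroman-6-yl]-5-bromo-4H-pyran-4-one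
Conditions: 11 (3 equiv), PdCl2(dppf) (cat.), K3PO4, 1,4-dioxane/H2O, 60 °C, slow addition of 8
Reagents that add atoms: none
Why: Suzuki–Miyaura coupling at a C–Br bond α to the pyranone carbonyl, which should undergo oxidative addition as readily as that of a 3-halochromone; the excess of symmetrical 11 should hold the reaction at mono-arylation, and unreacted 11 is recovered.

**Step 8**
Reactants: 13 methyl acetoacetate
Product: 14 methyl 3-(trimethylsilyloxy)but-2-enoate
Conditions: Me3SiCl, Et3N, hexane, 20 °C
Reagents that add atoms: chlorotrimethylsilane, C[Si](C)(C)Cl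
Why: O-silylation of the enol of a β-keto ester under soft enolisation; the amine salt is filtered off and the product distilled.

**Step 9**
Reactants: 14 methyl 3-(trimethylsilyloxy)but-2-enoate
Product: 15 (1Z)-1-methoxy-1,3-bis(trimethylsilyloxy)buta-1,3-diene
Conditions: LiN(iPr)2, THF, −78 °C; Me3SiCl, −78 → 20 °C
Reagents that add atoms: chlorotrimethylsilane, C[Si](C)(C)Cl
Why: LiN(iPr)2 removes a γ-hydrogen of the β-silyloxy enoate and the dienolate is silylated on oxygen, the standard preparation of a 1,3-bis(silyloxy)diene; the diene is used directly after removal of LiCl and solvent.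

**Step 10**
Reactants: 12 3-[8-(benzyloxy)-2,2-dimethylchroman-6-yl]-5-bromo-4H-pyran-4-one; 15 (1Z)-1-methoxy-1,3-bis(trimethylsilyloxy)buta-1,3-diene
Product: 19 3-[8-(benzyloxy)-2,2-dimethylchroman-6-yl]-5,7-dihydroxy-4H-chromen-4-one, via silyloxypyrylium triflate 16 (not isolated), via bromo ketal cycloadduct 17 (not isolated), via bis(trimethylsilyl) ether 18 (not isolated)
Conditions: Me3SiOTf (1.2 equiv), 2,6-di-tert-butyl-4-methylpyridine (2.5 equiv), CH2Cl2, 0 → 20 °C; 15 (2 equiv), −78 → 20 °C, then 40 °C; 1 M HCl, THF, 20 °C
Reagents that add atoms: none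
Why: Proposed new method: Me3SiOTf silylates the carbonyl oxygen of 12 to pyrylium salt 16, the CH2 terminus of diene 15 (its most nucleophilic carbon) adds to C6 of the pyrylium ring (the future C8a), and the dialkoxycarbenium ion so formed at the ester-level carbon is captured by the bromine-bearing silyl enol ether carbon (the future C4a) to give cycloadduct 17, a stepwise cationic [4+2] addition. Me3SiOTf then ionises the mixed ketal at C5 with loss of MeOSiMe3, loss of a proton from C8 leaves a 5,7-bis(silyloxy)cyclohexadiene in which the C4a–Br bond is allylic, and elimination of HBr across C4a–C8a aromatises ring A to 18, which the acid work-up desilylates; the bromine thus supplies the oxidation level and no oxidant is needed. The closest known reactions are the Diels–Alder–aromatisation of 1,1,3-trioxygenated dienes with haloquinones, where the halogen likewise sends the ketene acetal carbon to the halogen-bearing carbon and leaves as HX, and the Me3SiOTf-mediated addition of 1,3-bis(silyloxy)dienes to C2 of chromones through benzopyrylium triflates. Ring A closes in the 6-exo-trig mode (enol-exo attack on the carbenium carbon), and because the first bond is made by the CH2 terminus the oxygens fall on C5 and C7. No stereocentre is formed in the product, and the three of 17 are erased on aromatisation. The step needs site selectivity between the two enone termini of the pyranone: C6 lies next to the inductively withdrawing bromine and is open, whereas C2 is shielded by the twisted ring B and made less electrophilic by donation from this electron-rich aryl group, and only the adduct at C6 carries the leaving group that makes closure and aromatisation irreversible.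

**Step 11**
Reactants: 19 3-[8-(benzyloxy)-2,2-dimethylchroman-6-yl]-5,7-dihydroxy-4H-chromen-4-one
Product: 20 5,7-dihydroxy-3-(8-hydroxy-2,2-dimethylchroman-6-yl)-4H-chromen-4-one
Conditions: H2 (1 atm), Pd/C, EtOAc/MeOH, 20 °C
Reagents that add atoms: none
Why: Hydrogenolysis of the benzyl aryl ether over Pd/C; the reaction is stopped after uptake of one equivalent of hydrogen so that the C2=C3 bond of the chromone should not be reduced.

**Compound list**
1 | 5-bromo-2-hydroxy-3-methoxybenzaldehyde | O=Cc1cc(Br)cc(OC)c1O | starting material
2 | 4-bromo-2-(hydroxymethyl)-6-methoxyphenol | OCc1cc(Br)cc(OC)c1O | intermediate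
3 | isobutene (2-methylpropene) | C=C(C)C | starting material
4 | 4-bromo-2-methoxy-6-methylidenecyclohexa-2,4-dien-1-one (o-quinone methide) | C=C1C=C(Br)C=C(OC)C1=O | intermediate
5 | 6-bromo-8-methoxy-2,2-dimethylchroman | COc1cc(Br)cc2c1OC(C)(C)CC2 | intermediate
6 | 6-bromo-2,2-dimethylchroman-8-ol | Oc1cc(Br)cc2c1OC(C)(C)CC2 | intermediate
7 | 8-(benzyloxy)-6-bromo-2,2-dimethylchroman | Brc1cc(OCc2ccccc2)c2OC(C)(C)CCc2c1 | intermediate
8 | 2-[8-(benzyloxy)-2,2-dimethylchroman-6-yl]-4,4,5,5-tetramethyl-1,3,2-dioxaborolane | CC1(C)OB(OC1(C)C)c1cc(OCc2ccccc2)c2OC(C)(C)CCc2c1 | intermediate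
9 | 4H-pyran-4-one | O=c1ccocc1 | starting material
10 | 3-bromo-4H-pyran-4-one | O=c1ccocc1Br | intermediate
11 | 3,5-dibromo-4H-pyran-4-one | O=c1c(Br)cocc1Br | intermediate
12 | 3-[8-(benzyloxy)-2,2-dimethylchroman-6-yl]-5-bromo-4H-pyran-4-one | O=c1c(Br)cocc1-c1cc(OCc2ccccc2)c2OC(C)(C)CCc2c1 | intermediate
13 | methyl acetoacetate | COC(=O)CC(C)=O | starting material
14 | methyl 3-(trimethylsilyloxy)but-2-enoate (E/Z mixture) | COC(=O)C=C(C)O[Si](C)(C)C | intermediate
15 | (1Z)-1-methoxy-1,3-bis(trimethylsilyloxy)buta-1,3-diene | CO/C(O[Si](C)(C)C)=C/C(=C)O[Si](C)(C)C | intermediate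
16 | 3-[8-(benzyloxy)-2,2-dimethylchroman-6-yl]-5-bromo-4-(trimethylsilyloxy)pyrylium trifluoromethanesulfonate | C[Si](C)(C)Oc1c(Br)c[o+]cc1-c1cc(OCc2ccccc2)c2OC(C)(C)CCc2c1.[O-]S(=O)(=O)C(F)(F)F | intermediate
17 | 3-[8-(benzyloxy)-2,2-dimethylchroman-6-yl]-4a-bromo-5-methoxy-5,7-bis(trimethylsilyloxy)-4a,5,8,8a-tetrahydro-4H-chromen-4-one (mixture of diastereomers, configuration undefined and lost in the same step) | O=C1C(-c2cc(OCc3ccccc3)c3OC(C)(C)CCc3c2)=COC2CC(O[Si](C)(C)C)=CC(OC)(O[Si](C)(C)C)C12Br | intermediate
18 | 3-[8-(benzyloxy)-2,2-dimethylchroman-6-yl]-5,7-bis(trimethylsilyloxy)-4H-chromen-4-one | O=c1c(-c2cc(OCc3ccccc3)c3OC(C)(C)CCc3c2)coc2cc(O[Si](C)(C)C)cc(O[Si](C)(C)C)c12 | intermediate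
19 | 3-[8-(benzyloxy)-2,2-dimethylchroman-6-yl]-5,7-dihydroxy-4H-chromen-4-one | O=c1c(-c2cc(OCc3ccccc3)c3OC(C)(C)CCc3c2)coc2cc(O)cc(O)c12 | intermediate
20 | 5,7-dihydroxy-3-(8-hydroxy-2,2-dimethylchroman-6-yl)-4H-chromen-4-one | CC1(C)CCc2cc(-c3coc4cc(O)cc(O)c4c3=O)cc(O)c2O1 | target

**Step count and risks**
Total step count: 11 (steps 1–5 for the boronate, step 6 for the dibromopyranone, step 7 for the coupling, steps 8–9 for the diene, step 10 for ring A, step 11 for deprotection).
Longest linear sequence: 8 steps (steps 1, 2, 3, 4, 5, 7, 10, 11).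

Steps most likely to fail:

1. Step 10 (annulation of ring A). Three processes may defeat it. The diene may add to C2 of the pyrylium ion, next to ring B, instead of C6. The sequence may stop after the first carbon–carbon bond because the bromine-bearing silyl enol ether does not close onto the ester-level carbon, and the open-chain bromo keto ester may then alkylate itself on work-up. The pyranone ring may also open by loss of the ring oxygen from C8a before hydrogen bromide is lost. The fallback uses known isoflavone chemistry and brings ring A in preformed. It sets out from boronate 8. Commercially available 2',4',6'-trihydroxyacetophenone would be benzylated on the two hydroxyls that are not hydrogen-bonded (BnBr, K2CO3, acetone, reflux) to 1-[2,4-bis(benzyloxy)-6-hydroxyphenyl]ethanone F1. Condensation with N,N-dimethylformamide dimethyl acetal at 95 °C would give the enaminone (2E)-1-[2,4-bis(benzyloxy)-6-hydroxyphenyl]-3-(dimethylamino)prop-2-en-1-one F2. Iodine in methanol would close and iodinate this to 5,7-bis(benzyloxy)-3-iodo-4H-chromen-4-one F3. Suzuki–Miyaura coupling of F3 with 8 (Pd(PPh3)4, Na2CO3, DME/H2O, 80 °C) would give 5,7-bis(benzyloxy)-3-[8-(benzyloxy)-2,2-dimethylchroman-6-yl]-4H-chromen-4-one F4. Hydrogenolysis of the three benzyl ethers (H2, Pd/C) returns to the route at target 20.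

2. Step 7 (single Suzuki coupling). The second carbon–bromine bond of the pyranone may undergo oxidative addition at nearly the rate of the first, so that double arylation consumes the boronate. Aqueous base may also open the pyranone ring by conjugate addition. The fallback makes the two halogens different instead of relying on statistics. It sets out from 4H-pyran-4-one 9, which with one equivalent of bromine and then pyridine would give 3-bromo-4H-pyran-4-one 10, this time isolated. Iodination of the remaining α-position (I2, (NH4)2Ce(NO3)6, MeCN, 65 °C) would give 3-bromo-5-iodo-4H-pyran-4-one F5. Coupling of F5 with 8 at 20–40 °C (Pd(PPh3)4, K3PO4, 1,4-dioxane/H2O) should take place at the carbon–iodine bond only and returns to the route at 12.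

3. Step 2 (o-quinone methide cycloaddition). The quinone methide may be consumed by self-condensation (dimerisation or attack on the phenol ring of a second molecule) faster than the unactivated, gaseous alkene traps it. The fallback builds ring D stepwise through ionic chemistry. It sets out from aldehyde 1. Claisen–Schmidt condensation with excess acetone (aq. NaOH, 20 °C) would give (3E)-4-(5-bromo-2-hydroxy-3-methoxyphenyl)but-3-en-2-one F6. Hydrogenation of the alkene over sulfided Pt/C (H2, EtOAc), which spares the aryl bromide, would give 4-(5-bromo-2-hydroxy-3-methoxyphenyl)butan-2-one F7. Addition of MeMgBr (3 equiv, THF, 0 °C) would give 4-bromo-2-(3-hydroxy-3-methylbutyl)-6-methoxyphenol F8. Acid-catalysed cyclodehydration through the tertiary cation (TsOH, toluene, reflux) returns to the route at chroman 5.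

**Further compounds**
F1 | step 10 | 1-[2,4-bis(benzyloxy)-6-hydroxyphenyl]ethanone | CC(=O)c1c(O)cc(OCc2ccccc2)cc1OCc1ccccc1
F2 | step 10 | (2E)-1-[2,4-bis(benzyloxy)-6-hydroxyphenyl]-3-(dimethylamino)prop-2-en-1-one | CN(C)/C=C/C(=O)c1c(O)cc(OCc2ccccc2)cc1OCc1ccccc1
F3 | step 10 | 5,7-bis(benzyloxy)-3-iodo-4H-chromen-4-one | O=c1c(I)coc2cc(OCc3ccccc3)cc(OCc3ccccc3)c12
F4 | step 10 | 5,7-bis(benzyloxy)-3-[8-(benzyloxy)-2,2-dimethylchroman-6-yl]-4H-chromen-4-one | O=c1c(-c2cc(OCc3ccccc3)c3OC(C)(C)CCc3c2)coc2cc(OCc3ccccc3)cc(OCc3ccccc3)c12
F5 | step 7 | 3-bromo-5-iodo-4H-pyran-4-one | O=c1c(Br)cocc1I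
F6 | step 2 | (3E)-4-(5-bromo-2-hydroxy-3-methoxyphenyl)but-3-en-2-one | CC(=O)/C=C/c1cc(Br)cc(OC)c1O
F7 | step 2 | 4-(5-bromo-2-hydroxy-3-methoxyphenyl)butan-2-one | CC(=O)CCc1cc(Br)cc(OC)c1O
F8 | step 2 | 4-bromo-2-(3-hydroxy-3-methylbutyl)-6-methoxyphenol | CC(C)(O)CCc1cc(Br)cc(OC)c1O
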